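(Readings and results were generated by integration with constants of no real substance.)

Compare the east run with the flask: impurity and catalyst are equal, and east has twice the partner.

the same everywhere: starting material 0.30 M; free catalyst 1 mol% (in portions, 2)

|  | partner | impurity | remark | time |
|---|---|---|---|---|
| west | 1.2 equiv | 0.49 mM | run made earlier; portions every 5.0 s |  |
| north-west | 1.2 equiv | 2 mM | run made earlier; portions every 5.0 s |  |
| east | 2.4 equiv | 0.98 mM | run made earlier; portions every 5.0 s |  |
| flask | 1.20 equiv | 0.98 mM | the portions of free catalyst follow each other after 5.0 s, the first at the start | 15 min |

| run | time / min | product / % | starting material / % |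
|---|---|---|---|
| west | 1.33 | 45.1 | 55.3 |
| west | 2.50 | 51.5 | 49.2 |
| west | 4.00 | 54.5 | 45.2 |
| west | 6.00 | 57.5 | 42.9 |
| west | 10.0 | 59.0 | 40.4 |
| west | 20.0 | 62.6 | 37.6 |
| north-west | 3.00 | 39.4 | 60.5 |
| north-west | 6.00 | 45.5 | 54.7 |
| north-west | 10.0 | 49.2 | 50.9 |
| north-west | 12.0 | 49.9 | 49.7 |
| north-west | 15.0 | 51.8 | 48.4 |
| north-west | 20.0 | 53.6 | 46.5 |
| east | 4.00 | 78.9 | 21.1 |
| east | 8.00 | 82.7 | 17.8 |
| east | 10.0 | 83.7 | 16.2 |
| east | 15.0 | 85.7 | 14.8 |
| east | 20.0 | 85.8 | 14.0 |

(readings scatter by 0.3 percentage points)

- what was read earlier has a scatter of 0.3 percentage points, one standard deviation
- steps that have been proposed: starting material + partner + free catalyst <-> product + free catalyst; free catalyst + impurity -> spent catalyst A; 2 free catalyst <-> resting dimer; 2 free catalyst -> spent catalyst B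
- the reaction counts as stopped when no species that holds the starting material changes by six tenths of a point or more over the second half of the time

1. the state of affairs at 15 min: stopped, and by what, or still going (the partner has run out first / all of the starting material has reacted / it is still moving / forward and back rates have come level)
2. product at 15 min, in percent of the starting material charged
3. amount of product if the flask were left three thousand times as long, in percent of the starting material charged

Start with the bound from above. The west run has the flask's charges with less impurity, and impurity costs product: at 20.0 min, west shows 62.6% and north-west 53.6%. Interpolated on the logarithm of time, west stands at 61.1% at 15 min. The first bound from below is the north-west reading at that time, 51.8%, with more impurity.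

Now tighten the lower bound. East at 15.0 min gives 3.50 M⁻¹ for the catalyst dose, the time integral of forward rate constant times free catalyst. Reckon it as the natural logarithm of partner left over starting material left, each as a share of its own charge, divided by the difference of their charged concentrations. No proposed step that removes free catalyst contains the partner, and east and the flask carry equal impurity and equal catalyst, so they share one dose at equal time. Carried to the flask's charges, this reading gives 58.4%. Any back reaction would hold east back harder, since product over starting material times partner reads 12.4 M⁻¹ in east and 7.60 M⁻¹ reckoned for the flask. East's dose then reads low, which makes this a bound from below, within the scatter of the reading.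

The forecast gives 59%, it is still moving, and 73% at the long horizon, noting “Product is still gaining about 3 points between 7.5 and 15 min”. Its product lies inside my bracket.

    starting material + partner + free catalyst ⇌ product + free catalyst, rate k1*[starting material]*[partner]*[free catalyst] forward; the back reaction follows from the equilibrium constant (K = 36.0 M⁻¹, k = 53.0 M⁻² s⁻¹)
    free catalyst + impurity → spent catalyst A (k = 250 M⁻¹ s⁻¹)
    2 free catalyst ⇌ resting dimer (K = 580 M⁻¹, k = 390 M⁻¹ s⁻¹)
    2 free catalyst → spent catalyst B (k = 42.0 M⁻¹ s⁻¹)

The flask gives 59.3% at 15 min, inside the bracket, and 74.6% at the long horizon. The state at 15 min is: it is still moving, with a largest change of 3.2 percentage points in the share of any substrate or product over the second half of the time. Reckoned by the same formula from the flask's own product, the dose reads 3.63 M⁻¹, above east's 3.50 M⁻¹. Put into the neighbouring flask with 0.480 equiv of partner, now the limiting reagent, this dose gives 28.5% product, and that flask holds 28.7%.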